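## Retrosynthetic overview

1. Target 15 ⇒ Heck disconnection of the aryl–Cβ bond of the enone: aryl bromide 12 + 4‑hydroxyphenyl vinyl ketone 14 (ring A is bought).
2. 12 ⇒ one‑flask benzannulation/epoxide opening: methoxyalkyne 6 + bromo(vinyl)ketene 9; all six carbons of ring B are assembled de novo.
3. 6 ⇒ lithium methoxyacetylide (from chloroacetal 3) + triflate of the Sharpless epoxy alcohol 2 (from prenol 1).
4. Ring order: transient cyclobutenone → benzene ring B → dihydrofuran, all in step 4; the (R)‑epoxide is inverted to the (S)‑centre in that ring closure.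

Assumption: (2Z)-2-bromobut-2-enoic acid 7 and chloroketone 13 are taken as catalogue compounds; the Sharpless step is expected to give about 90% ee, raised if needed by recrystallising 12.

## Route

Step 1
Reactants: 1 3-methylbut-2-en-1-ol (prenol)
Product: 2 [(2R)-3,3-dimethyloxiran-2-yl]methanol
Conditions: Ti(OiPr)4 (5 mol %), D-(−)-diethyl tartrate (7 mol %), t-BuOOH (2 equiv, isooctane), 4 Å MS, CH2Cl2, −20 °C
Reagents that add atoms: tert-butyl hydroperoxide, CC(C)(C)OO
Why: Sharpless asymmetric epoxidation of a primary allylic alcohol; the D-(−)-tartrate catalyst delivers oxygen to the face that gives the (2R)-epoxy alcohol, which sets the only stereocentre of the route.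

Step 2
Reactants: 2 [(2R)-3,3-dimethyloxiran-2-yl]methanol, 3 2-chloro-1,1-dimethoxyethane
Product: 6 (2R)-2-(3-methoxyprop-2-yn-1-yl)-3,3-dimethyloxirane, via epoxy triflate 4 (not isolated), via lithium methoxyacetylide 5 (not isolated)
Conditions: (a) 2, Tf2O, 2,6-lutidine, CH2Cl2, −78 °C; cold pentane, filter; (b) 3 (2 equiv), LDA (6.2 equiv), THF, −78 → 0 °C; (c) solution a into b, DMPU, −78 → −20 °C
Reagents that add atoms: none
Why: Double elimination of the chloroacetal gives the alkoxyacetylide (Arens-type ynol ether synthesis), which displaces the primary triflate by SN2 faster than it can open the epoxide at its hindered secondary carbon, so the stereocentre is untouched.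

Step 3
Reactants: 7 (2Z)-2-bromobut-2-enoic acid
Product: 8 (2Z)-2-bromobut-2-enoyl chloride
Conditions: (COCl)2, DMF (cat.), CH2Cl2, 0 °C → rt; distil
Reagents that add atoms: oxalyl chloride, O=C(Cl)C(Cl)=O
Why: Standard acid chloride formation through the Vilsmeier-type chloroiminium catalyst; the alkene geometry is irrelevant because it is lost in the ketene.

Step 4
Reactants: 6 (2R)-2-(3-methoxyprop-2-yn-1-yl)-3,3-dimethyloxirane, 8 (2Z)-2-bromobut-2-enoyl chloride
Product: 12 2-[(2S)-5-bromo-4-methoxy-2,3-dihydro-1-benzofuran-2-yl]propan-2-ol, via bromo(vinyl)ketene 9 (not isolated), via 4-vinylcyclobutenone 10 (not isolated), via epoxy phenol 11 (not isolated)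
Conditions: 8 (1.5 equiv) added slowly to 6 and Et3N (2 equiv), toluene, 0 °C → rt; filter off Et3N·HCl; 100 °C, 3 h; then K2CO3, MeOH, 50 °C
Reagents that add atoms: none
Why: Proposed new method: Et3N dehydrochlorinates 8 through its γ-methyl group to ketene 9, the nucleophilic ynol ether carbon attacks the ketene carbonyl and [2+2] closure gives 10, which at 100 °C undergoes reversible 4π ring opening to a dienylketene, 6π electrocyclisation and tautomerisation to phenol 11 (OH ortho to the alkyl group, OMe meta, Br para), whose phenoxide opens the epoxide 5-exo-tet at the secondary carbon with inversion (R → S) to close the dihydrofuran; the closest known chemistry is the Danheiser benzannulation of vinylketenes with alkoxyalkynes (with the Wasserman ketene/alkoxyacetylene [2+2]) and the base-mediated cyclisation of o-(2,3-epoxy-3-methylbutyl)phenols.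

Step 5
Reactants: 12 2-[(2S)-5-bromo-4-methoxy-2,3-dihydro-1-benzofuran-2-yl]propan-2-ol, 13 3-chloro-1-(4-hydroxyphenyl)propan-1-one
Product: 15 (2E)-1-(4-hydroxyphenyl)-3-[(2S)-2-(2-hydroxypropan-2-yl)-4-methoxy-2,3-dihydro-1-benzofuran-5-yl]prop-2-en-1-one, via 4-hydroxyphenyl vinyl ketone 14 (not isolated)
Conditions: Pd(OAc)2 (5 mol %), P(o-tol)3 (12 mol %), Et3N (4 equiv), DMF, 100 °C
Reagents that add atoms: none
Why: Mizoroki–Heck reaction: Et3N releases the enone from 13 by E1cB loss of HCl, zerovalent palladium inserts into the C–Br bond, and syn insertion followed by syn β-hydride elimination gives the E-enone without touching the remote stereocentre.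

## Compound list

1 | 3-methylbut-2-en-1-ol | CC(C)=CCO | starting material
2 | [(2R)-3,3-dimethyloxiran-2-yl]methanol | OC[C@H]1OC1(C)C | intermediate
3 | 2-chloro-1,1-dimethoxyethane | COC(CCl)OC | starting material
4 | [(2R)-3,3-dimethyloxiran-2-yl]methyl trifluoromethanesulfonate | FC(F)(F)S(=O)(=O)OC[C@H]1OC1(C)C | intermediate
5 | lithium methoxyacetylide | [Li]C#COC | intermediate
6 | (2R)-2-(3-methoxyprop-2-yn-1-yl)-3,3-dimethyloxirane | COC#CC[C@H]1OC1(C)C | intermediate
7 | (2Z)-2-bromobut-2-enoic acid | C/C=C(\Br)C(=O)O | starting material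
8 | (2Z)-2-bromobut-2-enoyl chloride | C/C=C(\Br)C(Cl)=O | intermediate
9 | 2-bromobuta-1,3-dien-1-one | C=CC(Br)=C=O | intermediate
10 | 4-bromo-2-{[(2R)-3,3-dimethyloxiran-2-yl]methyl}-4-ethenyl-3-methoxycyclobut-2-en-1-one (both C4 epimers) | COC1=C(C[C@H]2OC2(C)C)C(=O)C1(Br)C=C | intermediate
11 | 4-bromo-2-{[(2R)-3,3-dimethyloxiran-2-yl]methyl}-3-methoxyphenol | COc1c(Br)ccc(O)c1C[C@H]1OC1(C)C | intermediate
12 | 2-[(2S)-5-bromo-4-methoxy-2,3-dihydro-1-benzofuran-2-yl]propan-2-ol | COc1c(Br)ccc2c1C[C@@H](C(C)(C)O)O2 | intermediate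
13 | 3-chloro-1-(4-hydroxyphenyl)propan-1-one | O=C(CCCl)c1ccc(O)cc1 | starting material
14 | 1-(4-hydroxyphenyl)prop-2-en-1-one | C=CC(=O)c1ccc(O)cc1 | intermediate
15 | (2E)-1-(4-hydroxyphenyl)-3-[(2S)-2-(2-hydroxypropan-2-yl)-4-methoxy-2,3-dihydro-1-benzofuran-5-yl]prop-2-en-1-one | COc1c(/C=C/C(=O)c2ccc(O)cc2)ccc2c1C[C@@H](C(C)(C)O)O2 | target

## Step count and risks

Total steps: 5. Longest linear sequence: 4 (steps 1, 2, 4, 5); step 3 is a one-step side branch.

**Step 4 (most likely to fail).** The α-bromo vinylketene may polymerise or add poorly. The zwitterion could also close directly to a six-membered ring, which would put Br ortho to OH. Residual chloride could open the epoxide. The fallback sets out from 6 and comes back at 12. 6 is taken through the same sequence with commercial (2E)-but-2-enoyl chloride and Et3N. The parent vinylketene buta-1,3-dien-1-one F1 is an established [2+2] partner and gives 2-{[(2R)-3,3-dimethyloxiran-2-yl]methyl}-4-ethenyl-3-methoxycyclobut-2-en-1-one F2. Heating gives 2-{[(2R)-3,3-dimethyloxiran-2-yl]methyl}-3-methoxyphenol F3, and K2CO3/MeOH gives 2-[(2S)-4-methoxy-2,3-dihydro-1-benzofuran-2-yl]propan-2-ol F4. The bromine is then introduced afterwards with N-bromosuccinimide in MeCN at −20 °C, para to the ring oxygen. The selectivity of this bromination over the 7-position is uncertain, so the 7-bromo isomer may have to be removed by chromatography to reach 12.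

**Step 2.** The triflate 4 is labile, and lithium methoxide or diisopropylamine in the acetylide solution can compete for it. The fallback sets out from 5 and comes back at 11, then 12; steps 1 and 2 are no longer needed. 5 is alkylated with 1-bromo-3-methylbut-2-ene (THF–DMPU) to 1-methoxy-5-methylhex-4-en-1-yne F5, which carries no epoxide. Benzannulation with 8 as in step 4 passes through 4-bromo-4-ethenyl-3-methoxy-2-(3-methylbut-2-en-1-yl)cyclobut-2-en-1-one F6 to 4-bromo-3-methoxy-2-(3-methylbut-2-en-1-yl)phenol F7. Acetylation (Ac2O, pyridine) gives 4-bromo-3-methoxy-2-(3-methylbut-2-en-1-yl)phenyl acetate F8. Shi epoxidation (D-fructose-derived ketone, KHSO5, K2CO3 buffer, MeCN–dimethoxymethane–H2O, 0 °C) gives 4-bromo-2-{[(2R)-3,3-dimethyloxiran-2-yl]methyl}-3-methoxyphenyl acetate F9. K2CO3/MeOH removes the acetate to give 11, which closes to 12 as in step 4. The stereocentre then comes from the Shi epoxidation.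

**Step 5.** Vinyl ketone 14 can oligomerise by oxa-Michael addition or polymerisation, and oxidative addition into the electron-rich, ortho-methoxy aryl bromide may be slow. The fallback sets out from 12 and comes back at 15. 12 is treated with n-BuLi (2.2 equiv, THF, −78 °C) to give lithium 2-[(2S)-5-lithio-4-methoxy-2,3-dihydro-1-benzofuran-2-yl]propan-2-olate F10. Quenching with DMF gives (2S)-2-(2-hydroxypropan-2-yl)-4-methoxy-2,3-dihydro-1-benzofuran-5-carbaldehyde F11. Claisen–Schmidt condensation of F11 with commercial 1-(4-hydroxyphenyl)ethan-1-one (KOH, EtOH–H2O, rt) gives 15.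

## Further compounds

F1 | step 4 | buta-1,3-dien-1-one | C=CC=C=O
F2 | step 4 | 2-{[(2R)-3,3-dimethyloxiran-2-yl]methyl}-4-ethenyl-3-methoxycyclobut-2-en-1-one | COC1=C(C[C@H]2OC2(C)C)C(=O)C1C=C
F3 | step 4 | 2-{[(2R)-3,3-dimethyloxiran-2-yl]methyl}-3-methoxyphenol | COc1cccc(O)c1C[C@H]1OC1(C)C
F4 | step 4 | 2-[(2S)-4-methoxy-2,3-dihydro-1-benzofuran-2-yl]propan-2-ol | COc1cccc2c1C[C@@H](C(C)(C)O)O2
F5 | step 2 | 1-methoxy-5-methylhex-4-en-1-yne | COC#CCC=C(C)C
F6 | step 2 | 4-bromo-4-ethenyl-3-methoxy-2-(3-methylbut-2-en-1-yl)cyclobut-2-en-1-one | COC1=C(CC=C(C)C)C(=O)C1(Br)C=C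
F7 | step 2 | 4-bromo-3-methoxy-2-(3-methylbut-2-en-1-yl)phenol | COc1c(Br)ccc(O)c1CC=C(C)C
F8 | step 2 | 4-bromo-3-methoxy-2-(3-methylbut-2-en-1-yl)phenyl acetate | COc1c(Br)ccc(OC(C)=O)c1CC=C(C)C
F9 | step 2 | 4-bromo-2-{[(2R)-3,3-dimethyloxiran-2-yl]methyl}-3-methoxyphenyl acetate | COc1c(Br)ccc(OC(C)=O)c1C[C@H]1OC1(C)C
F10 | step 5 | lithium 2-[(2S)-5-lithio-4-methoxy-2,3-dihydro-1-benzofuran-2-yl]propan-2-olate | COc1c([Li])ccc2c1C[C@@H](C(C)(C)O[Li])O2
F11 | step 5 | (2S)-2-(2-hydroxypropan-2-yl)-4-methoxy-2,3-dihydro-1-benzofuran-5-carbaldehyde | COc1c(C=O)ccc2c1C[C@@H](C(C)(C)O)O2
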